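**Retrosynthetic overview**
- The depside is cut at the aryl ester C–O bond into ring A acid chloride (2-heptyl-4,6-dimethoxybenzoyl chloride) and a ring B phenol whose carboxyl is masked as a benzyl ester, removed last by hydrogenolysis.
- The strategy rests on ring B: C1 carries the carboxyl, C2 the heptyl chain, C4 the acylated oxygen and C6 a methyl ether, so the C4 and C6 oxygens have to be told apart.
- Ring B is therefore built by a pyranone/ketene acetal cycloaddition–decarboxylation. The 2-pyranone supplies C1, C2, C5 and C6 with the C6 methoxy already in place. Ketene bis(trimethylsilyl) acetal supplies C3, C4 and the C4 oxygen as a labile silyl ether.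
- The pyranone comes from dibenzyl 3-oxopentanedioate by C-acylation with octanoyl chloride, lactonisation and O-methylation. Ring A comes from 1-bromo-3,5-dimethoxybenzene by Kumada coupling, Vilsmeier formylation, Pinnick oxidation and chlorination.
- Ring order: pyranone ring (step 2), then ring B (step 5); ring A is bought as an arene.

Key step: step 5

Remark (assumption): dibenzyl 3-oxopentanedioate and heptylmagnesium bromide (ether solution) are taken as purchasable; the target is achiral, so no stereocentre has to be set.

**Route**

Step 1
Reactants: 1 dibenzyl 3-oxopentanedioate; 2 octanoyl chloride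
Product: 3 dibenzyl 2-octanoyl-3-oxopentanedioate
Conditions: MgCl2, pyridine, CH2Cl2, 0 °C to rt; then 1 M HCl
Reagents that add atoms: none
Why: Rathke-type soft enolisation, in which MgCl2 chelation lets pyridine form the magnesium enolate of the beta-keto ester, which is C-acylated by the acid chloride, and the more acidic product stays bound as its magnesium chelate, which should suppress a second acylation.

Step 2
Reactants: 3 dibenzyl 2-octanoyl-3-oxopentanedioate
Product: 4 benzyl 2-heptyl-4-hydroxy-6-oxo-6H-pyran-3-carboxylate
Conditions: DBU, toluene, 110 °C; then 1 M HCl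
Reagents that add atoms: none
Why: Base-mediated lactonisation of a 3,5-dioxo ester to a 4-hydroxy-2-pyranone, in which the enol oxygen of the octanoyl ketone attacks the remote benzyl ester in the only possible six-membered closure, and the benzyl alcohol released cannot scramble the remaining benzyl ester.

Step 3
Reactants: 4 benzyl 2-heptyl-4-hydroxy-6-oxo-6H-pyran-3-carboxylate
Product: 5 benzyl 2-heptyl-4-methoxy-6-oxo-6H-pyran-3-carboxylate
Conditions: Me2SO4, K2CO3, acetone, reflux
Reagents that add atoms: dimethyl sulfate COS(=O)(=O)OC
Why: Williamson-type O-methylation of the vinylogous acid, which under these conditions should favour the 4-methoxy-2-pyranone over the isomeric 2-methoxy-4-pyranone, the latter being separable by chromatography if it forms.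

Step 4
Reactants: 6 trimethylsilyl acetate
Product: 8 ketene bis(trimethylsilyl) acetal [1,1-bis(trimethylsilyloxy)ethene], via lithium enolate 7 (not isolated)
Conditions: LiN(iPr)2, THF, −78 °C; then Me3SiCl, −78 °C to rt; distillation
Reagents that add atoms: chlorotrimethylsilane C[Si](C)(C)Cl
Why: Kinetic deprotonation of the silyl ester alpha-CH followed by O-silylation of the enolate is the standard preparation of ketene bis(silyl) acetals, and the product is distilled with exclusion of moisture.

Step 5
Reactants: 5 benzyl 2-heptyl-4-methoxy-6-oxo-6H-pyran-3-carboxylate; 8 ketene bis(trimethylsilyl) acetal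
Product: 12 benzyl 2-heptyl-4-hydroxy-6-methoxybenzoate, via bicyclic lactone 9 (not isolated), via silyl ketal diene 10 (not isolated), via aryl silyl ether 11 (not isolated)
Conditions: 8 (excess), mesitylene, sealed tube, 150 °C; then 1 M HCl, THF, rt
Reagents that add atoms: none
Why: The electron-rich CH2 terminus of 8 bonds to the heptyl-bearing pyranone carbon, which is the beta-carbon of the benzyl acrylate unit and the most electron-poor diene terminus, and the bis(silyloxy)-substituted carbon then bonds to the pyranone CH next to the lactone carbonyl in a concerted asynchronous or stepwise [4+2] closure that gives the bridged lactone 9. Cycloreversion of 9 expels carbon dioxide to give diene 10, 1,2-elimination of trimethylsilanol across the former acetal CH2–C(OSiMe3)2 bond aromatises it to silyl ether 11, and dilute acid cleaves the aryl O–Si bond to the free phenol 12. The closest known reaction is the inverse-electron-demand Diels–Alder/decarboxylation benzannulation of 2-pyranone-5-carboxylates (coumalates) with ketene acetals, which gives 4-oxygenated benzoates. Ring B is closed by an intermolecular [4+2] cycloaddition that forms the ring B C2–C3 and C4–C5 bonds, followed by retro-[4+2] loss of the lactone bridge; the two bridgehead stereocentres of 9 are fixed relative to each other by the bicycle, are racemic and vanish on aromatisation, so no stereocontrol is required. The selectivity needed is regiochemical, with the oxygen-bearing acetal carbon ending para to the ester at ring B C4 and not at C3, and it is secured by the polarisation of the pyranone by its ester and lactone carbonyls together with the fact that 8 is nucleophilic only at CH2. Because the 4-methoxy and heptyl groups make this pyranone less electrophilic than a coumalate, an excess of 8 and a sealed vessel at 150 °C are planned.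

Step 6
Reactants: 13 1-bromo-3,5-dimethoxybenzene; 14 heptylmagnesium bromide
Product: 15 1-heptyl-3,5-dimethoxybenzene
Conditions: NiCl2(dppp) (cat.), THF/Et2O, 0 °C to reflux
Reagents that add atoms: none
Why: Kumada–Tamao–Corriu coupling of an aryl bromide with a primary alkyl Grignard reagent, where the chelating diphosphine on nickel should suppress beta-hydride elimination.

Step 7
Reactants: 15 1-heptyl-3,5-dimethoxybenzene
Product: 17 2-heptyl-4,6-dimethoxybenzaldehyde, via iminium salt 16 (not isolated)
Conditions: POCl3, DMF, 0 °C to 70 °C; then H2O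
Reagents that add atoms: N,N-dimethylformamide CN(C)C=O; water O
Why: Vilsmeier–Haack formylation, which on 5-alkylresorcinol dimethyl ethers should go mainly at the position next to the alkyl chain (para to one methoxy, ortho to the other) rather than at the more crowded position between the two methoxy groups, and the iminium salt is hydrolysed on aqueous work-up.

Step 8
Reactants: 17 2-heptyl-4,6-dimethoxybenzaldehyde
Product: 18 2-heptyl-4,6-dimethoxybenzoic acid
Conditions: NaClO2, NaH2PO4, 2-methyl-2-butene, t-BuOH/H2O, rt
Reagents that add atoms: sodium chlorite [Na+].[O-]Cl=O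
Why: Pinnick oxidation of the aldehyde by chlorous acid, with 2-methyl-2-butene trapping hypochlorous acid so that the electron-rich ring is not chlorinated.

Step 9
Reactants: 18 2-heptyl-4,6-dimethoxybenzoic acid
Product: 19 2-heptyl-4,6-dimethoxybenzoyl chloride
Conditions: (COCl)2, DMF (cat.), CH2Cl2, 0 °C to rt; used crude
Reagents that add atoms: oxalyl chloride O=C(Cl)C(=O)Cl
Why: DMF-catalysed acid chloride formation under mild, non-aqueous conditions that should avoid protodecarboxylation of the electron-rich acid.

Step 10
Reactants: 12 benzyl 2-heptyl-4-hydroxy-6-methoxybenzoate; 19 2-heptyl-4,6-dimethoxybenzoyl chloride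
Product: 20 benzyl 2-heptyl-4-[(2-heptyl-4,6-dimethoxybenzoyl)oxy]-6-methoxybenzoate
Conditions: Et3N, DMAP (cat.), CH2Cl2, 0 °C to 40 °C
Reagents that add atoms: none
Why: DMAP-catalysed acylation of the only free hydroxyl, at ring B C4, through the acylpyridinium ion, which should overcome the hindrance of the doubly ortho-substituted acid chloride and leave the benzyl ester untouched.

Step 11
Reactants: 20 benzyl 2-heptyl-4-[(2-heptyl-4,6-dimethoxybenzoyl)oxy]-6-methoxybenzoate
Product: 21 2-heptyl-4-[(2-heptyl-4,6-dimethoxybenzoyl)oxy]-6-methoxybenzoic acid (target)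
Conditions: H2 (1 atm), Pd/C, EtOAc, rt
Reagents that add atoms: none
Why: Hydrogenolysis of the benzylic C–O bond of the benzyl ester over Pd/C, to which the aryl ester linkage, the methyl ethers and the alkyl chains are inert.

**Compound list**
1 | dibenzyl 3-oxopentanedioate | O=C(CC(=O)OCc1ccccc1)CC(=O)OCc1ccccc1 | starting material
2 | octanoyl chloride | CCCCCCCC(=O)Cl | starting material
3 | dibenzyl 2-octanoyl-3-oxopentanedioate (racemic, largely enolised) | CCCCCCCC(=O)C(C(=O)OCc1ccccc1)C(=O)CC(=O)OCc1ccccc1 | intermediate
4 | benzyl 2-heptyl-4-hydroxy-6-oxo-6H-pyran-3-carboxylate | CCCCCCCc1oc(=O)cc(O)c1C(=O)OCc1ccccc1 | intermediate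
5 | benzyl 2-heptyl-4-methoxy-6-oxo-6H-pyran-3-carboxylate | CCCCCCCc1oc(=O)cc(OC)c1C(=O)OCc1ccccc1 | intermediate
6 | trimethylsilyl acetate | CC(=O)O[Si](C)(C)C | starting material
7 | lithium 1-(trimethylsilyloxy)ethenolate | [Li+].C=C([O-])O[Si](C)(C)C | intermediate
8 | ketene bis(trimethylsilyl) acetal, 1,1-bis(trimethylsilyloxy)ethene | C=C(O[Si](C)(C)C)O[Si](C)(C)C | intermediate
9 | benzyl 1-heptyl-5-methoxy-3-oxo-8,8-bis(trimethylsilyloxy)-2-oxabicyclo[2.2.2]oct-5-ene-6-carboxylate (racemic; bridgeheads fixed by the bicycle) | CCCCCCCC12CC(O[Si](C)(C)C)(O[Si](C)(C)C)C(C(=O)O1)C(OC)=C2C(=O)OCc1ccccc1 | intermediate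
10 | benzyl 2-heptyl-6-methoxy-4,4-bis(trimethylsilyloxy)cyclohexa-1,5-diene-1-carboxylate | CCCCCCCC1=C(C(=O)OCc2ccccc2)C(OC)=CC(O[Si](C)(C)C)(O[Si](C)(C)C)C1 | intermediate
11 | benzyl 2-heptyl-6-methoxy-4-(trimethylsilyloxy)benzoate | CCCCCCCc1cc(O[Si](C)(C)C)cc(OC)c1C(=O)OCc1ccccc1 | intermediate
12 | benzyl 2-heptyl-4-hydroxy-6-methoxybenzoate | CCCCCCCc1cc(O)cc(OC)c1C(=O)OCc1ccccc1 | intermediate
13 | 1-bromo-3,5-dimethoxybenzene | COc1cc(OC)cc(Br)c1 | starting material
14 | heptylmagnesium bromide | CCCCCCC[Mg]Br | starting material
15 | 1-heptyl-3,5-dimethoxybenzene | CCCCCCCc1cc(OC)cc(OC)c1 | intermediate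
16 | [(2-heptyl-4,6-dimethoxyphenyl)methylidene]dimethyliminium dichlorophosphate | CCCCCCCc1cc(OC)cc(OC)c1C=[N+](C)C.[O-]P(=O)(Cl)Cl | intermediate
17 | 2-heptyl-4,6-dimethoxybenzaldehyde | CCCCCCCc1cc(OC)cc(OC)c1C=O | intermediate
18 | 2-heptyl-4,6-dimethoxybenzoic acid | CCCCCCCc1cc(OC)cc(OC)c1C(=O)O | intermediate
19 | 2-heptyl-4,6-dimethoxybenzoyl chloride | CCCCCCCc1cc(OC)cc(OC)c1C(=O)Cl | intermediate
20 | benzyl 2-heptyl-4-[(2-heptyl-4,6-dimethoxybenzoyl)oxy]-6-methoxybenzoate | CCCCCCCc1cc(OC(=O)c2c(CCCCCCC)cc(OC)cc2OC)cc(OC)c1C(=O)OCc1ccccc1 | intermediate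
21 | 2-heptyl-4-[(2-heptyl-4,6-dimethoxybenzoyl)oxy]-6-methoxybenzoic acid | CCCCCCCc1cc(OC(=O)c2c(CCCCCCC)cc(OC)cc2OC)cc(OC)c1C(=O)O | target

**Totals**
Total step count: 11.
Longest linear sequence: 6 steps (steps 1, 2, 3, 5, 10, 11; the ring A line, steps 6, 7, 8, 9, 10, 11, is equally long).

**Steps most likely to fail**

1. Step 5. The cycloaddition may not start, because the 4-methoxy and heptyl groups raise the pyranone LUMO and crowd the electrophilic terminus. Prolonged heating may then isomerise the ketene acetal to its C-silyl ester, or lead to conjugate displacement of the methoxy group instead of ring closure. The fallback sets out from 15 and comes back to the route at 20. It differentiates the ring B oxygens by hydrogen bonding rather than by ring construction. Ether 15 is demethylated with BBr3 (CH2Cl2, −78 °C to rt) to 5-heptylbenzene-1,3-diol F1. This is carboxylated next to the chain with methoxymagnesium methyl carbonate (MeOMgOCO2Me, DMF, 120 °C; cold acidic work-up) to 2-heptyl-4,6-dihydroxybenzoic acid F2. Alkylation of the carboxylate (benzyl bromide, KHCO3, DMF, rt) should give benzyl 2-heptyl-4,6-dihydroxybenzoate F3. Its C4 hydroxyl, which is not hydrogen-bonded to the ester, is acylated selectively with acid chloride 19 (Et3N, DMAP cat., CH2Cl2, 0 °C) to benzyl 2-heptyl-4-[(2-heptyl-4,6-dimethoxybenzoyl)oxy]-6-hydroxybenzoate F4. The remaining chelated C6 hydroxyl is then methylated (MeI, K2CO3, acetone, reflux) to give 20.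

2. Step 2. Under base the triacylmethane may lose its octanoyl group by retro-Claisen cleavage with the liberated benzyl alcohol, or lactonisation may stay incomplete. The fallback sets out from 2 and comes back at 4. Octanoyl chloride 2 is condensed with 2,2-dimethyl-1,3-dioxane-4,6-dione (pyridine, CH2Cl2, 0 °C) to 5-(1-hydroxyoctylidene)-2,2-dimethyl-1,3-dioxane-4,6-dione F5. Heating F5 with benzyl alcohol in toluene should give benzyl 3-oxodecanoate F6. This beta-keto ester is condensed with malonyl dichloride (CH2Cl2, rt to reflux), which C-acylates the alpha-carbon and O-acylates the enol, closing pyranone 4 directly.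

3. Step 10. Acyl transfer from the doubly ortho-substituted acid chloride to the weakly nucleophilic phenol, deactivated by its para ester, may be slow enough for hydrolysis of the acid chloride to compete. The fallback sets out from 18 and 12 and comes back at 20. Acid 18 is activated in the flask with trifluoroacetic anhydride (toluene, rt) as 2-heptyl-4,6-dimethoxybenzoic trifluoroacetic anhydride F7. This electron-rich mixed anhydride ionises readily towards the acylium ion and should acylate phenol 12 to give 20 without isolation of an acid chloride.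

**Further compounds**
F1 | step 5 | 5-heptylbenzene-1,3-diol | CCCCCCCc1cc(O)cc(O)c1
F2 | step 5 | 2-heptyl-4,6-dihydroxybenzoic acid | CCCCCCCc1cc(O)cc(O)c1C(=O)O
F3 | step 5 | benzyl 2-heptyl-4,6-dihydroxybenzoate | CCCCCCCc1cc(O)cc(O)c1C(=O)OCc1ccccc1
F4 | step 5 | benzyl 2-heptyl-4-[(2-heptyl-4,6-dimethoxybenzoyl)oxy]-6-hydroxybenzoate | CCCCCCCc1cc(OC(=O)c2c(CCCCCCC)cc(OC)cc2OC)cc(O)c1C(=O)OCc1ccccc1
F5 | step 2 | 5-(1-hydroxyoctylidene)-2,2-dimethyl-1,3-dioxane-4,6-dione | CCCCCCCC(O)=C1C(=O)OC(C)(C)OC1=O
F6 | step 2 | benzyl 3-oxodecanoate | CCCCCCCC(=O)CC(=O)OCc1ccccc1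
F7 | step 10 | 2-heptyl-4,6-dimethoxybenzoic trifluoroacetic anhydride | CCCCCCCc1cc(OC)cc(OC)c1C(=O)OC(=O)C(F)(F)F
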